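**Retrosynthetic overview**

1. Numbering (germacrane): ring C1–C10; C2 carries the angelate, C6 the acetate, C7 the isopropyl group (C11 is its methine), C8 is the CH2 next to C7, and C4 and C10 carry the methyls. The esters and both oxiranes (C1–C10–O and C4–C5–O) go back to the (1(10)E,4E)-cyclodecadiene-2,6-diol 19 by site-selective acylation and one double hydroxyl-directed epoxidation.
2. The ten-membered ring is opened between C7 and C8. The isopropyl group is carried as the strained 2,2-dimethyloxirane C7–C11–O and C8 as a lithiated phenyl sulfone, which opens the oxirane at C7 (10-exo-tet, inversion). The enabling feature: C7 is the one ring stereocentre without a heteroatom, its branch C11 can be tied to it in a three-membered ring with an oxygen leaving group, and its neighbour C8 is a plain CH2 that can bear a removable carbanion-stabilising group.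
3. The sulfonyl group on C8 and the hydroxyl on C11 are then excised reductively. C7 comes from Sharpless epoxidation of prenol plus SN2 inversion, C6 from Felkin–Anh addition to the epoxy aldehyde, C2 from catalytic asymmetric propargylation.
4. The open chain 13 grows linearly from but-3-ynyl phenyl sulfone: two zirconium-catalysed carboalumination/iodination cycles give both (E)-CH2–C(CH3)=CH units; formylation/propargylation adds C2–C5 and a Nozaki–Hiyama–Kishi coupling adds C6, C7 and C11.
5. Order of ring formation: oxirane C7–C11–O (step 6, temporary) → ten-membered carbocycle (step 10) → oxiranes C4–C5–O and C1–C10–O (both in step 15).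

Key step: step 10

Remark: the (R)-enantiomer of the phosphoric acid catalyst in step 4 is assumed to direct Re-face propargylation of enal 5, by analogy with its allylborations; if the sense proves opposite, the (S)-catalyst is used.

**Route**

Step 1
Reactants: 1 4-bromobut-1-yne
Product: 2 (but-3-yn-1-ylsulfonyl)benzene
Conditions: PhSO2Na, Bu4NI (cat.), DMF, 60 °C
Reagents that add atoms: sodium benzenesulfinate, [Na+].[O-]S(=O)c1ccccc1
Why: SN2 S-alkylation of the sulfinate by the primary bromide should give the sulfone whose α-CH2 (the later C8) becomes the carbanion site of the key step.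

Step 2
Reactants: 2 (but-3-yn-1-ylsulfonyl)benzene
Product: 4 {[(3E)-4-iodo-3-methylbut-3-en-1-yl]sulfonyl}benzene, via alkenyl(dimethyl)alane 3 (not isolated)
Conditions: Me3Al, Cp2ZrCl2 (0.25 equiv), CH2Cl2, 0 to 23 °C; then I2, THF, −30 °C
Reagents that add atoms: trimethylaluminium, C[Al](C)C; iodine, II
Why: zirconium-catalysed syn-carboalumination of the terminal alkyne puts the methyl group on the internal carbon and aluminium on the terminus, and iodinolysis with retention should give the (E)-vinyl iodide that fixes the C1=C10 geometry.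

Step 3
Reactants: 4 {[(3E)-4-iodo-3-methylbut-3-en-1-yl]sulfonyl}benzene
Product: 5 (2E)-3-methyl-5-(phenylsulfonyl)pent-2-enal
Conditions: CO (3 atm), Bu3SnH (slow addition), Pd(PPh3)4 (4 mol%), THF, 50 °C
Reagents that add atoms: carbon monoxide, [C-]#[O+]
Why: palladium-catalysed reductive carbonylation (formylation) of a vinyl iodide with CO and tin hydride proceeds with retention of alkene geometry and should give the (E)-enal carrying C2.

Step 4
Reactants: 5 (2E)-3-methyl-5-(phenylsulfonyl)pent-2-enal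
Product: 6 (4R,5E)-6-methyl-8-(phenylsulfonyl)oct-5-en-1-yn-4-ol
Conditions: allenylboronic acid pinacol ester, (R)-3,3'-bis(2,4,6-triisopropylphenyl)-1,1'-binaphthyl-2,2'-diyl hydrogen phosphate (5 mol%), 4 Å molecular sieves, toluene, −20 °C
Reagents that add atoms: allenylboronic acid pinacol ester, C=C=CB1OC(C)(C)C(C)(C)O1
Why: chiral phosphoric acid-catalysed asymmetric propargylation (SE2' transfer from the allenylboronate through a six-membered cyclic transition state) should add the propargyl group to the Re face of the aldehyde and set C2 as R by catalyst control.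

Step 5
Reactants: 6 (4R,5E)-6-methyl-8-(phenylsulfonyl)oct-5-en-1-yn-4-ol
Product: 8 (1E,4R,5E)-1-iodo-2,6-dimethyl-8-(phenylsulfonyl)octa-1,5-dien-4-ol, via alkenylalane 7 (not isolated)
Conditions: Me3Al (3.5 equiv), Cp2ZrCl2 (0.3 equiv), CH2Cl2, 0 to 23 °C; then I2, THF, −30 °C
Reagents that add atoms: trimethylaluminium, C[Al](C)C; iodine, II
Why: a second zirconium-catalysed carboalumination/iodinolysis, run on the aluminium alkoxide as for but-3-yn-1-ol itself, should give the (E)-vinyl iodide that fixes the C4=C5 geometry without touching C2.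

Step 6
Reactants: 9 3-methylbut-2-en-1-ol (prenol)
Product: 10 [(2S)-3,3-dimethyloxiran-2-yl]methanol
Conditions: Ti(OiPr)4 (5 mol%), L-(+)-diethyl tartrate (6 mol%), t-BuOOH, 4 Å molecular sieves, CH2Cl2, −20 °C
Reagents that add atoms: tert-butyl hydroperoxide, CC(C)(C)OO
Why: Sharpless asymmetric epoxidation of the primary allylic alcohol with the L-(+)-tartrate should give the (S)-epoxy alcohol, which fixes by reagent control the oxirane carbon that becomes C7.

Step 7
Reactants: 10 [(2S)-3,3-dimethyloxiran-2-yl]methanol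
Product: 11 (2R)-3,3-dimethyloxirane-2-carbaldehyde
Conditions: Dess–Martin periodinane, NaHCO3, CH2Cl2, 0 °C; used at once
Reagents that add atoms: none
Why: buffered Dess–Martin oxidation should give the α,β-epoxy aldehyde without opening the oxirane or epimerising its stereocentre (the descriptor changes only through the priority rules).

Step 8
Reactants: 8 (1E,4R,5E)-1-iodo-2,6-dimethyl-8-(phenylsulfonyl)octa-1,5-dien-4-ol; 11 (2R)-3,3-dimethyloxirane-2-carbaldehyde
Product: 12 (1S,2E,5R,6E)-1-[(2S)-3,3-dimethyloxiran-2-yl]-3,7-dimethyl-9-(phenylsulfonyl)nona-2,6-diene-1,5-diol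
Conditions: CrCl2 (4 equiv), NiCl2 (1 mol%), DMSO–THF, 23 °C
Reagents that add atoms: none
Why: the Nozaki–Hiyama–Kishi coupling tolerates the free hydroxyl, the sulfone and the oxirane, and Felkin–Anh addition of the alkenylchromium anti to the oxirane C–O bond should set C6 as the anti (erythro) epoxy alcohol.

Step 9
Reactants: 12 (1S,2E,5R,6E)-1-[(2S)-3,3-dimethyloxiran-2-yl]-3,7-dimethyl-9-(phenylsulfonyl)nona-2,6-diene-1,5-diol
Product: 13 1,5-bis-O-[tert-butyl(dimethyl)silyl] ether of 12
Conditions: TBSOTf (2.5 equiv), 2,6-lutidine, CH2Cl2, −78 to 0 °C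
Reagents that add atoms: tert-butyldimethylsilyl trifluoromethanesulfonate, CC(C)(C)[Si](C)(C)OS(=O)(=O)C(F)(F)F
Why: silylation of both secondary hydroxyls under non-nucleophilic base removes the acidic protons and blocks Payne rearrangement of the C6 alkoxide before the carbanion chemistry.

Step 10
Reactants: 13 1,5-bis-O-[tert-butyl(dimethyl)silyl] ether of 12
Product: 15 2-[(1R,2S,3E,6R,7E)-2,6-bis{[tert-butyl(dimethyl)silyl]oxy}-4,8-dimethyl-10-(phenylsulfonyl)cyclodeca-3,7-dien-1-yl]propan-2-ol (both epimers at the sulfonyl carbon), via lithium α-sulfonyl carbanion 14 (not isolated)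
Conditions: n-BuLi (1.05 equiv), THF, −78 °C; then DMPU, dilution to 0.003 M, −78 to 25 °C; NH4Cl (aq), 0 °C
Reagents that add atoms: none
Why: Deprotonation α to the sulfone gives carbanion 14, which attacks the less substituted oxirane carbon C7 in an SN2 process; release of the strain of the C7–C11–O ring is the driving force and the tertiary alkoxide at C11 the leaving group. The closest known reaction type is the intramolecular alkylation of sulfur-stabilised carbanions by terminal trisubstituted oxiranes, which closes ten- and fourteen-membered terpenoid carbocycles. The ten-membered ring closes in the 10-exo-tet mode, because the breaking C7–O bond lies outside the new ring. C7 is formed with clean inversion, so its configuration is dictated by the oxirane made in step 6; the sulfonyl-bearing C8 forms as an epimer mixture that converges in step 13. The step needs attack at C7 rather than at the quaternary C11 (SN2 preference for the secondary carbon), cyclisation rather than oligomerisation (high dilution, and the two (E)-trisubstituted alkenes remove rotors from the chain), and substitution rather than base-induced isomerisation of the oxirane to an allylic alkoxide (soft sulfonyl carbanion, DMPU); a cold quench limits silyl migration from the C6 oxygen to the new C11 alkoxide.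

Step 11
Reactants: 15 macrocyclic hydroxy sulfone
Product: 16 methyl 2-[(1R,2S,3E,6R,7E)-2,6-bis{[tert-butyl(dimethyl)silyl]oxy}-4,8-dimethyl-10-(phenylsulfonyl)cyclodeca-3,7-dien-1-yl]propan-2-yl oxalate
Conditions: ClC(O)CO2Me, DMAP (cat.), pyridine, CH2Cl2, 0 to 23 °C
Reagents that add atoms: methyl chlorooxoacetate, COC(=O)C(Cl)=O
Why: acylation of the tertiary C11 alcohol with the unhindered oxalyl chloride half-ester should give the radical precursor for deoxygenation.

Step 12
Reactants: 16 tertiary methyl oxalate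
Product: 17 {[(2S,3S,4E,7R,8E)-3,7-bis{[tert-butyl(dimethyl)silyl]oxy}-5,9-dimethyl-2-(propan-2-yl)cyclodeca-4,8-dien-1-yl]sulfonyl}benzene (both epimers at C1)
Conditions: Bu3SnH, Et3B, air (trace), toluene, 25 to 40 °C
Reagents that add atoms: none
Why: Barton–McCombie-type radical deoxygenation of the tertiary oxalate gives the C11 radical, which is reduced to the isopropyl group without touching C7, and the low temperature avoids Cope rearrangement of the (E,E)-cyclodeca-1,5-diene.

Step 13
Reactants: 17 isopropyl sulfone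
Product: 18 (1E,3R,5E,7R,8S)-3,7-bis{[tert-butyl(dimethyl)silyl]oxy}-1,5-dimethyl-8-(propan-2-yl)cyclodeca-1,5-diene
Conditions: Na(Hg) (6% Na), Na2HPO4, MeOH–THF, −20 to 0 °C
Reagents that add atoms: none
Why: reductive desulfonylation with sodium amalgam replaces the C8 sulfonyl group by hydrogen, so both C8 epimers converge on one compound.

Step 14
Reactants: 18 bis-silyl ether
Product: 19 (1R,2E,5R,6E,10S)-3,7-dimethyl-10-(propan-2-yl)cyclodeca-2,6-diene-1,5-diol
Conditions: Bu4NF, THF, 0 to 35 °C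
Reagents that add atoms: none
Why: fluoride cleavage of both silyl ethers under non-acidic conditions should free the two allylic alcohols without transannular cyclisation of the acid-sensitive diene.

Step 15
Reactants: 19 (1R,2E,5R,6E,10S)-3,7-dimethyl-10-(propan-2-yl)cyclodeca-2,6-diene-1,5-diol
Product: 20 (1S,2R,4S,5S,6R,7S,10S)-1,10:4,5-diepoxygermacrane-2,6-diol
Conditions: VO(acac)2 (5 mol%), t-BuOOH (2.4 equiv), CH2Cl2, 0 to 23 °C
Reagents that add atoms: tert-butyl hydroperoxide, CC(C)(C)OO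
Why: in this double hydroxyl-directed (vanadium-catalysed) epoxidation, A(1,3) strain with the cis methyl keeps each carbinol C–H in the alkene plane and the hydroxyl on the outer face, so oxygen is delivered syn to OH and should give the threo epoxy alcohols, i.e. 1S,10S from C2 and 4S,5S from C6.

Step 16
Reactants: 20 (1S,2R,4S,5S,6R,7S,10S)-1,10:4,5-diepoxygermacrane-2,6-diol; 21 angelic acid
Product: 23 (1S,2R,4S,5S,6R,7S,10S)-1,10:4,5-diepoxy-6-hydroxygermacran-2-yl (2Z)-2-methylbut-2-enoate, via mixed anhydride 22 (not isolated)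
Conditions: 2,4,6-trichlorobenzoyl chloride, Et3N, toluene, 23 °C; then 20, toluene, 60 °C
Reagents that add atoms: none
Why: Yamaguchi-type esterification through the mixed anhydride, run without a nucleophilic catalyst, should keep the (Z)-geometry of the angeloyl group and acylate the less hindered C2 hydroxyl in preference to the C6 hydroxyl next to the isopropyl-bearing C7.

Step 17
Reactants: 23 C2 angelate with free C6 hydroxyl
Product: 24 (1S,2R,4S,5S,6R,7S,10S)-6-acetoxy-1,10:4,5-diepoxygermacran-2-yl (2Z)-2-methylbut-2-enoate (target)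
Conditions: Ac2O, DMAP (cat.), pyridine, CH2Cl2, 23 °C
Reagents that add atoms: acetic anhydride, CC(=O)OC(C)=O
Why: nucleophile-catalysed acetylation of the remaining hindered secondary alcohol should complete the target without affecting the oxiranes or the conjugated ester.

**Compound list**

1 | 4-bromobut-1-yne | C#CCCBr | starting material
2 | (but-3-yn-1-ylsulfonyl)benzene | C#CCCS(=O)(=O)c1ccccc1 | intermediate
3 | dimethyl[(1E)-2-methyl-4-(phenylsulfonyl)but-1-en-1-yl]alane | C[Al](C)/C=C(\C)CCS(=O)(=O)c1ccccc1 | intermediate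
4 | {[(3E)-4-iodo-3-methylbut-3-en-1-yl]sulfonyl}benzene | I/C=C(\C)CCS(=O)(=O)c1ccccc1 | intermediate
5 | (2E)-3-methyl-5-(phenylsulfonyl)pent-2-enal | O=C/C=C(\C)CCS(=O)(=O)c1ccccc1 | intermediate
6 | (4R,5E)-6-methyl-8-(phenylsulfonyl)oct-5-en-1-yn-4-ol | C#CC[C@@H](O)/C=C(\C)CCS(=O)(=O)c1ccccc1 | intermediate
7 | dimethylaluminium alkoxide of (1E,4R,5E)-1-(dimethylalanyl)-2,6-dimethyl-8-(phenylsulfonyl)octa-1,5-dien-4-ol | C[Al](C)/C=C(\C)C[C@@H](O[Al](C)C)/C=C(\C)CCS(=O)(=O)c1ccccc1 | intermediate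
8 | (1E,4R,5E)-1-iodo-2,6-dimethyl-8-(phenylsulfonyl)octa-1,5-dien-4-ol | I/C=C(\C)C[C@@H](O)/C=C(\C)CCS(=O)(=O)c1ccccc1 | intermediate
9 | 3-methylbut-2-en-1-ol (prenol) | CC(C)=CCO | starting material
10 | [(2S)-3,3-dimethyloxiran-2-yl]methanol | OC[C@@H]1OC1(C)C | intermediate
11 | (2R)-3,3-dimethyloxirane-2-carbaldehyde | O=C[C@@H]1OC1(C)C | intermediate
12 | (1S,2E,5R,6E)-1-[(2S)-3,3-dimethyloxiran-2-yl]-3,7-dimethyl-9-(phenylsulfonyl)nona-2,6-diene-1,5-diol | O=S(=O)(c1ccccc1)CC/C(C)=C/[C@H](O)C/C(C)=C/[C@H](O)[C@@H]1OC1(C)C | intermediate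
13 | 1,5-bis-O-[tert-butyl(dimethyl)silyl] ether of 12 | O=S(=O)(c1ccccc1)CC/C(C)=C/[C@H](O[Si](C)(C)C(C)(C)C)C/C(C)=C/[C@H](O[Si](C)(C)C(C)(C)C)[C@@H]1OC1(C)C | intermediate
14 | 9-lithio derivative of 13 (lithium α-sulfonyl carbanion) | [Li]C(S(=O)(=O)c1ccccc1)C/C(C)=C/[C@H](O[Si](C)(C)C(C)(C)C)C/C(C)=C/[C@H](O[Si](C)(C)C(C)(C)C)[C@@H]1OC1(C)C | intermediate
15 | 2-[(1R,2S,3E,6R,7E)-2,6-bis{[tert-butyl(dimethyl)silyl]oxy}-4,8-dimethyl-10-(phenylsulfonyl)cyclodeca-3,7-dien-1-yl]propan-2-ol (both C10 epimers) | O=S(=O)(c1ccccc1)C1C/C(C)=C/[C@H](O[Si](C)(C)C(C)(C)C)C/C(C)=C/[C@H](O[Si](C)(C)C(C)(C)C)[C@@H]1C(C)(C)O | intermediate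
16 | methyl 2-[(1R,2S,3E,6R,7E)-2,6-bis{[tert-butyl(dimethyl)silyl]oxy}-4,8-dimethyl-10-(phenylsulfonyl)cyclodeca-3,7-dien-1-yl]propan-2-yl oxalate | O=S(=O)(c1ccccc1)C1C/C(C)=C/[C@H](O[Si](C)(C)C(C)(C)C)C/C(C)=C/[C@H](O[Si](C)(C)C(C)(C)C)[C@@H]1C(C)(C)OC(=O)C(=O)OC | intermediate
17 | {[(2S,3S,4E,7R,8E)-3,7-bis{[tert-butyl(dimethyl)silyl]oxy}-5,9-dimethyl-2-(propan-2-yl)cyclodeca-4,8-dien-1-yl]sulfonyl}benzene (both C1 epimers) | O=S(=O)(c1ccccc1)C1C/C(C)=C/[C@H](O[Si](C)(C)C(C)(C)C)C/C(C)=C/[C@H](O[Si](C)(C)C(C)(C)C)[C@@H]1C(C)C | intermediate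
18 | (1E,3R,5E,7R,8S)-3,7-bis{[tert-butyl(dimethyl)silyl]oxy}-1,5-dimethyl-8-(propan-2-yl)cyclodeca-1,5-diene | C1C/C(C)=C/[C@H](O[Si](C)(C)C(C)(C)C)C/C(C)=C/[C@H](O[Si](C)(C)C(C)(C)C)[C@@H]1C(C)C | intermediate
19 | (1R,2E,5R,6E,10S)-3,7-dimethyl-10-(propan-2-yl)cyclodeca-2,6-diene-1,5-diol | C1C/C(C)=C/[C@H](O)C/C(C)=C/[C@H](O)[C@@H]1C(C)C | intermediate
20 | (1S,2R,4S,5S,6R,7S,10S)-1,10:4,5-diepoxygermacrane-2,6-diol | C1C[C@]2(C)O[C@H]2[C@H](O)C[C@]3(C)O[C@H]3[C@H](O)[C@@H]1C(C)C | intermediate
21 | angelic acid, (2Z)-2-methylbut-2-enoic acid | C/C=C(/C)C(=O)O | starting material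
22 | (2Z)-2-methylbut-2-enoic 2,4,6-trichlorobenzoic anhydride | C/C=C(/C)C(=O)OC(=O)c1c(Cl)cc(Cl)cc1Cl | intermediate
23 | (1S,2R,4S,5S,6R,7S,10S)-1,10:4,5-diepoxy-6-hydroxygermacran-2-yl (2Z)-2-methylbut-2-enoate | C1C[C@]2(C)O[C@H]2[C@H](OC(=O)/C(C)=C\C)C[C@]3(C)O[C@H]3[C@H](O)[C@@H]1C(C)C | intermediate
24 | (1S,2R,4S,5S,6R,7S,10S)-6-acetoxy-1,10:4,5-diepoxygermacran-2-yl (2Z)-2-methylbut-2-enoate | C/C=C(/C)C(=O)O[C@@H]1C[C@]2(C)O[C@H]2[C@H](OC(C)=O)[C@H](C(C)C)CC[C@]2(C)O[C@@H]12 | target

**Step count**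

Total: 17 steps. Longest linear sequence: 15 steps (steps 1–5 and 8–17); steps 6 and 7 form the side branch.

**Steps most likely to fail**

Step 10 (ring closure). SN2 attack at C7, which sits between the silyloxy-bearing C6 and the quaternary C11, may be slower than base-induced isomerisation of the oxirane to an allylic alkoxide or than intermolecular alkylation. The fallback makes the same C7–C8 bond without the ring-strain penalty and closes the ring at C5–C6 instead. It sets out from 8 and 10 and comes back at 15.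
- Epoxy alcohol 10 would be silylated (TBSCl, imidazole) to tert-butyl{[(2S)-3,3-dimethyloxiran-2-yl]methoxy}dimethylsilane F1.
- The dianion of 8 (LiN(iPr)2, 2.1 equiv, THF–DMPU, −78 °C) would open an excess of F1 at the secondary oxirane carbon with inversion (BF3·OEt2 assistance if needed) to give (1E,4R,5E,9R)-9-({[tert-butyl(dimethyl)silyl]oxy}methyl)-1-iodo-2,6,10-trimethyl-8-(phenylsulfonyl)undeca-1,5-diene-4,10-diol F2.
- HF·pyridine would remove the primary silyl group to give the triol (1E,4R,5E,9R)-9-(hydroxymethyl)-1-iodo-2,6,10-trimethyl-8-(phenylsulfonyl)undeca-1,5-diene-4,10-diol F3.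
- TEMPO/PhI(OAc)2 would oxidise only the primary alcohol to the β-hydroxy aldehyde F4.
- An intramolecular Nozaki–Hiyama–Kishi reaction (CrCl2, NiCl2 cat., DMSO, high dilution) would close the ten-membered ring to the macrocyclic triol F5; its C6 epimers would be separated.
- TBSOTf (2.1 equiv, 2,6-lutidine, −78 °C) on the two secondary hydroxyls would give 15.

Step 8 (coupling with the epoxy aldehyde). Facial selectivity at the aldehyde may be poor, and the chromium and nickel salts may open the oxirane by Lewis acid catalysis. The fallback sets C6 by chelation-controlled reduction instead of by addition. It sets out from 8 and comes back at 13.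
- 8 would be silylated (TBSCl, imidazole) to the silyl ether F6.
- F6 would be coupled with 11 as in step 8 to the C6-epimeric alcohols of F7, (1S,2E,5R,6E)-5-{[tert-butyl(dimethyl)silyl]oxy}-1-[(2S)-3,3-dimethyloxiran-2-yl]-3,7-dimethyl-9-(phenylsulfonyl)nona-2,6-dien-1-ol.
- The mixture would be oxidised (Dess–Martin periodinane) to the α,β-epoxy enone F8.
- Zn(BH4)2 (Et2O, −30 °C) would reduce F8 through the chelate between the ketone and oxirane oxygens, returning F7 as the single anti (erythro) epimer.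
- TBSOTf would then give 13.

Step 16 (angeloylation). The activated angeloyl unit may isomerise from Z to E (tiglate formation) at the mixed-anhydride stage. The fallback builds the (Z)-alkene on the ester instead; it still relies on the C2-over-C6 site preference. It sets out from 20 and comes back at 24.
- 20 would be acylated at C2 with 2-[bis(2,2,2-trifluoroethoxy)phosphoryl]propanoic acid (DCC, DMAP cat., CH2Cl2, 0 °C) to the phosphonate ester F9, which cannot isomerise.
- Acetylation of the C6 hydroxyl (Ac2O, pyridine) would give the acetate F10.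
- Still–Gennari olefination of F10 (KN(SiMe3)2, 18-crown-6, acetaldehyde, THF, −78 °C) would form the (Z)-2-methylbut-2-enoate and give 24 directly.

**Further compounds**

F1 | step 10 | tert-butyl{[(2S)-3,3-dimethyloxiran-2-yl]methoxy}dimethylsilane | CC(C)(C)[Si](C)(C)OC[C@@H]1OC1(C)C
F2 | step 10 | (1E,4R,5E,9R)-9-({[tert-butyl(dimethyl)silyl]oxy}methyl)-1-iodo-2,6,10-trimethyl-8-(phenylsulfonyl)undeca-1,5-diene-4,10-diol (C8 epimers) | I/C=C(\C)C[C@@H](O)/C=C(\C)CC(S(=O)(=O)c1ccccc1)[C@H](CO[Si](C)(C)C(C)(C)C)C(C)(C)O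
F3 | step 10 | (1E,4R,5E,9R)-9-(hydroxymethyl)-1-iodo-2,6,10-trimethyl-8-(phenylsulfonyl)undeca-1,5-diene-4,10-diol (C8 epimers) | I/C=C(\C)C[C@@H](O)/C=C(\C)CC(S(=O)(=O)c1ccccc1)[C@H](CO)C(C)(C)O
F4 | step 10 | β-hydroxy aldehyde from F3: (2S,5E,7R,9E)-7-hydroxy-2-(2-hydroxypropan-2-yl)-10-iodo-5,9-dimethyl-3-(phenylsulfonyl)deca-5,9-dienal (C3 epimers) | I/C=C(\C)C[C@@H](O)/C=C(\C)CC(S(=O)(=O)c1ccccc1)[C@H](C=O)C(C)(C)O
F5 | step 10 | (1S,2E,5R,6E,10R)-10-(2-hydroxypropan-2-yl)-3,7-dimethyl-9-(phenylsulfonyl)cyclodeca-2,6-diene-1,5-diol (C9 epimers) | O=S(=O)(c1ccccc1)C1C/C(C)=C/[C@H](O)C/C(C)=C/[C@H](O)[C@@H]1C(C)(C)O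
F6 | step 8 | tert-butyl{[(1E,4R,5E)-1-iodo-2,6-dimethyl-8-(phenylsulfonyl)octa-1,5-dien-4-yl]oxy}dimethylsilane | I/C=C(\C)C[C@@H](O[Si](C)(C)C(C)(C)C)/C=C(\C)CCS(=O)(=O)c1ccccc1
F7 | step 8 | (1S,2E,5R,6E)-5-{[tert-butyl(dimethyl)silyl]oxy}-1-[(2S)-3,3-dimethyloxiran-2-yl]-3,7-dimethyl-9-(phenylsulfonyl)nona-2,6-dien-1-ol | O=S(=O)(c1ccccc1)CC/C(C)=C/[C@H](O[Si](C)(C)C(C)(C)C)C/C(C)=C/[C@H](O)[C@@H]1OC1(C)C
F8 | step 8 | (2E,5R,6E)-5-{[tert-butyl(dimethyl)silyl]oxy}-1-[(2R)-3,3-dimethyloxiran-2-yl]-3,7-dimethyl-9-(phenylsulfonyl)nona-2,6-dien-1-one | O=S(=O)(c1ccccc1)CC/C(C)=C/[C@H](O[Si](C)(C)C(C)(C)C)C/C(C)=C/C(=O)[C@@H]1OC1(C)C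
F9 | step 16 | (1S,2R,4S,5S,6R,7S,10S)-1,10:4,5-diepoxy-6-hydroxygermacran-2-yl 2-[bis(2,2,2-trifluoroethoxy)phosphoryl]propanoate | C1C[C@]2(C)O[C@H]2[C@H](OC(=O)C(C)P(=O)(OCC(F)(F)F)OCC(F)(F)F)C[C@]3(C)O[C@H]3[C@H](O)[C@@H]1C(C)C
F10 | step 16 | (1S,2R,4S,5S,6R,7S,10S)-6-acetoxy-1,10:4,5-diepoxygermacran-2-yl 2-[bis(2,2,2-trifluoroethoxy)phosphoryl]propanoate | C1C[C@]2(C)O[C@H]2[C@H](OC(=O)C(C)P(=O)(OCC(F)(F)F)OCC(F)(F)F)C[C@]3(C)O[C@H]3[C@H](OC(C)=O)[C@@H]1C(C)C
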